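All runs come from a simulation with made-up constants, noise included.

Late in the gamma run, at 10.0 h, the substrate reads 0% and the target stands at 42%. I read the target share of consumed substrate (the selectivity) there as 42.0%, with the scatter of those readings, 1.5 percentage points, on it.

| flask | substrate | temperature | remark | time |
|---|---|---|---|---|
| theta | 10 mM | 0 °C | run made earlier |  |
| gamma | 40 mM | 12 °C | run made earlier |  |
| noon | 20 mM | 5 °C |  | 10 h |
| autumn | 20 mM | 20 °C |  | 10 h |

| run | time / h | target / % | substrate / % |
|---|---|---|---|
| theta | 0.833 | 2 | 92 |
| theta | 2.50 | 2 | 78 |
| theta | 5.00 | 12 | 59 |
| theta | 8.00 | 17 | 44 |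
| theta | 10.0 | 25 | 34 |
| gamma | 0.833 | 12 | 40 |
| gamma | 2.50 | 39 | 1 |
| gamma | 5.00 | 41 | 0 |
| gamma | 8.00 | 43 | 0 |
| gamma | 10.0 | 42 | 0 |

(readings scatter by 1.5 percentage points)

- which of these there is most of at the end, counted by the substrate in it, noon (target / substrate)
- which of these there is most of at the end, counted by the substrate in it, autumn (target / substrate)
- the largest of these amounts at the end, in percent of the substrate charged, noon
- the largest of these amounts at the end, in percent of the substrate charged, autumn



I turn the question round: what would put substrate ahead of target at the end? If a fraction of the charge is left and the share holds, substrate leads once that fraction exceeds the share of the part consumed. I get 29.6% for the crossover remainder, the fraction left at which substrate and target stand equal.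

Now the early end. In theta the substrate reads 92% at 0.833 h and 34% at 10.0 h, which I read as a first-order loss constant of 0.109 h⁻¹. Gamma's first reading gives 1.10 h⁻¹, about ten times theta's.

Joining the ends, noon's remainder stays above the crossover through 10 h only if its loss constant is under 0.122 h⁻¹, which is 1.12 times theta's reading and under gamma's. But noon has twice theta's charge and stands at 5 °C against 0 °C, so I expect it to pass that easily. Autumn, at 20 °C, is warmer than gamma. I commit to target in both flasks, near the share.

The forecast also says target for noon and target for autumn, with 38% (29% to 47%) for noon and 40% (31% to 47%) for autumn, both under my share. It notes that late theta increments “hint at slightly better selectivity when cold or dilute”.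

Noon ends with target at 47.7% and substrate at 1.16%; autumn ends with target at 53.1% and substrate at 0%.

    2 substrate → homo dimer (k = 0.138 M⁻¹ min⁻¹, Ea = 65.0 kJ mol⁻¹)
    substrate + target → 2 target (k = 0.986 M⁻¹ min⁻¹, Ea = 60.0 kJ mol⁻¹)
    substrate → target (k = 3.44 × 10⁻⁴ min⁻¹, Ea = 92.0 kJ mol⁻¹)
    (constants at 5 °C)

Both marks stand, and noon's remainder lies far below the crossover. The amounts stand 9.7 points and 13 points above the forecast. Noon's target stands at 47.7% at the end because of the step to homo dimer: without that step the same flask gives >99.9%. The repeat of noon at −10 °C ends with substrate at 56.2%, above the crossover, and there substrate does lead, though the share does not hold in that flask: its target, at 5.21%, is 11.9% of the part consumed.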